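X, the initiator, is the currency of this ledger; Z, the monomer, joins chains as L. Keep the books on both and read the length as monomer in chains over chains begun.

| setting | Thursday's | Wednesday's | Tuesday's | ochre | red |
|---|---|---|---|---|---|
| Z | 20 mM | 20 mM | 40 mM | 20 mM | 20 mM |
| X | 0.35 mM | 1.4 mM | 0.70 mM | 0.70 mM | 0.70 mM |
| remark | run made earlier | run made earlier | run made earlier |  |  |
| time |  |  |  | 4.0 min | 1.2 min |

| run | time / min | L / % |
|---|---|---|
| Thursday's | 0.667 | 54.8 |
| Thursday's | 1.33 | 89.4 |
| Thursday's | 2.00 | 96.4 |
| Thursday's | 2.50 | 99.7 |
| Thursday's | 3.00 | 99.6 |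
| Wednesday's | 0.250 | 24.8 |
| Wednesday's | 0.500 | 75.1 |
| Wednesday's | 0.833 | 94.3 |
| Wednesday's | 1.50 | 100.4 |
| Wednesday's | 3.00 | 100.6 |
| Tuesday's | 0.250 | 21.5 |
| Tuesday's | 0.833 | 89.5 |
| Tuesday's | 1.33 | 96.3 |
| Tuesday's | 2.50 | 100.9 |
| Tuesday's | 3.00 | 99.8 |

(readings scatter by 1 percentage point)

- the average divides the monomer in chains by the number of chains begun, living and dead together
- the numbers in the tables scatter with a standard deviation of 1 percentage point
- the earlier runs do not show the number of chains; that part of a forecast is a guess

- which of the two ends with the longer chains by the average number of monomer units in a chain (chains begun, living or dead) ("neither" if they lie within 10 %) (ochre / red / neither)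
- average number of monomer units in a chain (chains begun, living or dead) at the end, ochre
- average number of monomer units in a chain (chains begun, living or dead) at the end, red

1. Enter Z first. Read the last rows: Thursday's gives 99.6 %, Wednesday's 100.6 % and Tuesday's 99.8 %, each at 3.00 min. Ochre has the X of Tuesday's and runs longer, to 4.0 min, so close its Z into L.

2. Enter red's shorter time. Tuesday's, with red's X but 40 mM of Z, reads 96.3 % at 1.33 min, and red stops at 1.2 min. Expect red's L a few points below complete.

3. Enter X. Allow each X at most one chain. Divide c(Z) by c(X) as charged: 28.6 units, the floor length, the average length if each X charged begins one chain and the charged Z ends in L.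

4. Open a second column for X that begins no chain. The readings show L and no chains, so this column stays unknown. Write the length as the floor times the fraction of Z in L, divided by the share of X that has begun chains.

5. Commit to the floor and no further: my reckoning gives no figure for the share, so it names no winner.

The forecast goes further. It names red, with 43 for ochre (range 28 to 120) and 90 for red (range 27 to 300), and calls that part a guess. Its ground: “Ochre has therefore started more chains for almost the same monomer, so red should be longer”.

The flasks give neither: ochre 69.0, red 70.1.

    Z + E → L + E, rate k1*[E]*[Z] (k = 352 M⁻¹ s⁻¹)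
    Q → D (k = 0.00809 s⁻¹)
    Z + Q → E + L (k = 2.72 M⁻¹ s⁻¹)
    2 E → G (k = 71.8 M⁻¹ s⁻¹)
    X → Q (k = 0.0296 s⁻¹)

Close the books with the floor. Ochre at 4.00 min has begun c(E) + 2 c(G) = 0.289 mM of chains, so floor over length gives a share of 41.4 %, while Q and D hold 0.410 mM. Red at 1.20 min has begun 0.269 mM. Now take a neighbour of ochre, charged with 0.42 mM of X and read at 4.00 min. Its floor is 47.6, its chains come to 0.214 mM, and Q and D hold 0.205 mM. Its length is 93.0, a share of 51.2 %.

The numbers in the tables were generated by integration for an exercise; scatter was added.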